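## Retrosynthetic overview

1. Cembrane numbering is used: C1 = ring CH carrying C15(=C16H2)–C17O2; C2 = ring CH2; C3 = CHOH; C4–O–C7 = oxolane; C8 = C(CH3)OH; C11 = C=O; C12 = C(CH3)–O–C17. Late unveilings: C11=O from a C10≡C11 alkyne (hydration steered by the C8 hydroxyl), C3–OH from a C3 ketone, the seven-membered lactone from the seco acid.
2. Key disconnection C1–C2 (the bond the cembrane cyclase makes): intramolecular SN2′ alkylation. Enabling feature: C1 is the allylic carbon of the 2-methylene carboxyl unit C16=C15–C17, so it is the SN2′ terminus of a Morita–Baylis–Hillman carbonate made from a C1 aldehyde and tert-butyl acrylate. C2 is the only enolizable carbon of a C3 methyl ketone, because C4 is a fully substituted oxolane carbon.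
3. Linear precursor: C9–C10 by acetylide opening of a C8–C9 epoxide. West half (C2–C9, oxolane) from (R)-linalool; east half (C10–C14, C1) from geraniol via (R)-dehydrolinalool; C15–C17 from tert-butyl acrylate.
4. Ring order: oxolane (step 2), then 14-membered carbocycle (step 14), then seven-membered lactone (step 16). Stereocenters: C4 from linalool, C7/C8 and C12 by Sharpless epoxidations, C1 by the chiral amine catalyst, C3 by CBS reduction.

Key step: step 14

Remark: the target is taken in the open form drawn (C8 hydroxyl, C11 ketone); a ring-closed hemiketal, if populated, is the same compound in equilibrium.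

## Route

Step 1
Reactants: 1 (R)-(−)-linalool, (3R)-3,7-dimethylocta-1,6-dien-3-ol
Product: 2 (2E,6R)-2,6-dimethylocta-2,7-diene-1,6-diol
Conditions: SeO2 (cat.), t-BuOOH, salicylic acid (cat.), CH2Cl2, rt
Reagents that add atoms: tert-butyl hydroperoxide, CC(C)(C)OO
Why: SeO2-catalysed allylic oxidation (ene reaction, then [2,3]-shift) attacks only the (E)-methyl group of the trisubstituted alkene, the vinyl group and the tertiary carbinol (C4, from the chiral pool) being inert; no new stereocenter.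

Step 2
Reactants: 2 (2E,6R)-2,6-dimethylocta-2,7-diene-1,6-diol
Product: 4 (2R)-2-[(2S,5R)-5-ethenyl-5-methyloxolan-2-yl]propane-1,2-diol, via epoxy diol 3 (not isolated)
Conditions: Ti(OiPr)4 (cat.), D-(−)-diethyl tartrate, t-BuOOH, 4 Å MS, CH2Cl2, −20 °C; then camphorsulfonic acid (cat.), rt
Reagents that add atoms: tert-butyl hydroperoxide, CC(C)(C)OO
Why: Sharpless asymmetric epoxidation of the (E)-allylic alcohol with D-(−)-diethyl tartrate should give the (7R,8R)-epoxide 3 under reagent control, and the C4 hydroxyl then opens it at C7 with inversion in a 5-exo-tet cyclization (the usual C3-opening of a titanium-bound 2,3-epoxy alcohol, completed by acid), which sets 7S, keeps 8R and gives the 2,5-cis oxolane.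

Step 3
Reactants: 4 (2R)-2-[(2S,5R)-5-ethenyl-5-methyloxolan-2-yl]propane-1,2-diol
Product: 6 (2R)-2-[(2S,5R)-5-ethenyl-5-methyloxolan-2-yl]-2-methyloxirane, via monotosylate 5 (not isolated)
Conditions: TsCl, pyridine, CH2Cl2, 0 °C; then K2CO3, MeOH, rt
Reagents that add atoms: none
Why: Only the primary hydroxyl is sulfonylated, and the tertiary C8 alkoxide then displaces the tosylate (Williamson-type 3-exo-tet closure) without touching the C8–O bond, so C8 keeps its configuration.

Step 4
Reactants: 7 geraniol, (2E)-3,7-dimethylocta-2,6-dien-1-ol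
Product: 8 [(2R,3R)-3-methyl-3-(4-methylpent-3-en-1-yl)oxiran-2-yl]methanol
Conditions: Ti(OiPr)4 (cat.), D-(−)-diethyl tartrate, t-BuOOH, 4 Å MS, CH2Cl2, −20 °C
Reagents that add atoms: tert-butyl hydroperoxide, CC(C)(C)OO
Why: Sharpless asymmetric epoxidation of geraniol with D-(−)-diethyl tartrate gives the (2R,3R)-epoxy alcohol, whose quaternary carbon becomes C12 (R) of the target.

Step 5
Reactants: 8 [(2R,3R)-3-methyl-3-(4-methylpent-3-en-1-yl)oxiran-2-yl]methanol
Product: 9 (2S,3R)-2-(chloromethyl)-3-methyl-3-(4-methylpent-3-en-1-yl)oxirane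
Conditions: PPh3, CCl4, NaHCO3, reflux
Reagents that add atoms: tetrachloromethane, ClC(Cl)(Cl)Cl
Why: Appel chlorination converts the primary alcohol into the chloride under neutral conditions that leave the trisubstituted epoxide intact.

Step 6
Reactants: 9 (2S,3R)-2-(chloromethyl)-3-methyl-3-(4-methylpent-3-en-1-yl)oxirane
Product: 10 (3R)-3,7-dimethyloct-6-en-1-yn-3-ol
Conditions: n-BuLi (3.3 equiv), THF, −40 °C to 0 °C; aqueous work-up
Reagents that add atoms: none
Why: Base-induced double elimination of the 2,3-epoxy chloride (α-deprotonation, epoxide opening to the chloroalkenyl alkoxide, loss of HCl) gives the terminal alkyne; the C–O bond at the stereocenter is never broken, so (R) is retained.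

Step 7
Reactants: 10 (3R)-3,7-dimethyloct-6-en-1-yn-3-ol
Product: 11 {[(3R)-3,7-dimethyloct-6-en-1-yn-3-yl]oxy}triethylsilane
Conditions: Et3SiOTf, 2,6-lutidine, CH2Cl2, −78 °C to 0 °C
Reagents that add atoms: triethylsilyl trifluoromethanesulfonate, CC[Si](CC)(CC)OS(=O)(=O)C(F)(F)F
Why: Silylation of the tertiary propargylic alcohol with the silyl triflate masks O12, which would otherwise form a lactol with the C1 aldehyde of step 10 and compete as a nucleophile in step 14.

Step 8
Reactants: 11 {[(3R)-3,7-dimethyloct-6-en-1-yn-3-yl]oxy}triethylsilane; 6 (2R)-2-[(2S,5R)-5-ethenyl-5-methyloxolan-2-yl]-2-methyloxirane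
Product: 12 (2R,6R)-2-[(2S,5R)-5-ethenyl-5-methyloxolan-2-yl]-6,10-dimethyl-6-[(triethylsilyl)oxy]undec-9-en-4-yn-2-ol
Conditions: 11, n-BuLi, THF, −78 °C; BF3·OEt2; then 6, −78 °C; aqueous work-up
Reagents that add atoms: none
Why: Yamaguchi–Hirao alkynylation: the lithium acetylide, activated by BF3·OEt2, opens the 2,2-disubstituted epoxide at its unsubstituted carbon (C9) in an SN2 reaction, forming C9–C10 and leaving C8 untouched.

Step 9
Reactants: 12 (2R,6R)-2-[(2S,5R)-5-ethenyl-5-methyloxolan-2-yl]-6,10-dimethyl-6-[(triethylsilyl)oxy]undec-9-en-4-yn-2-ol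
Product: 13 1-[(2R,5S)-5-{(2R,6R)-2-hydroxy-6,10-dimethyl-6-[(triethylsilyl)oxy]undec-9-en-4-yn-2-yl}-2-methyloxolan-2-yl]ethan-1-one
Conditions: PdCl2 (10 mol%), Cu(OAc)2 (20 mol%), O2 (1 atm), DMA–H2O (7:1), rt
Reagents that add atoms: water, O
Why: Tsuji–Wacker oxidation: divalent palladium hydroxypalladates only the monosubstituted vinyl group, in the Markovnikov sense (the trisubstituted alkene is inert), giving the methyl ketone whose methyl carbon is C2 and whose carbonyl carbon is C3.

Step 10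
Reactants: 13 1-[(2R,5S)-5-{(2R,6R)-2-hydroxy-6,10-dimethyl-6-[(triethylsilyl)oxy]undec-9-en-4-yn-2-yl}-2-methyloxolan-2-yl]ethan-1-one
Product: 14 (4R,8R)-8-[(2S,5R)-5-acetyl-5-methyloxolan-2-yl]-8-hydroxy-4-methyl-4-[(triethylsilyl)oxy]non-5-ynal
Conditions: O3, CH2Cl2–MeOH, pyridine, −78 °C; then Me2S
Reagents that add atoms: ozone, [O-][O+]=O
Why: Ozonolysis with reductive work-up cleaves the only remaining alkene, the electron-rich trisubstituted one, much faster than the alkyne, giving the C1 aldehyde.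

Step 11
Reactants: 14 (4R,8R)-8-[(2S,5R)-5-acetyl-5-methyloxolan-2-yl]-8-hydroxy-4-methyl-4-[(triethylsilyl)oxy]non-5-ynal; 15 tert-butyl prop-2-enoate (tert-butyl acrylate)
Product: 16 tert-butyl (6R,10R)-10-[(2S,5R)-5-acetyl-5-methyloxolan-2-yl]-3,10-dihydroxy-6-methyl-2-methylidene-6-[(triethylsilyl)oxy]undec-7-ynoate (both C3 epimers of the chain, i.e. both epimers at cembrane C1)
Conditions: quinuclidin-3-ol (cat.), 15 (neat, excess), rt
Reagents that add atoms: none
Why: Morita–Baylis–Hillman reaction of the unhindered aldehyde with tert-butyl acrylate installs C15–C17 with the methylene in place; the hindered methyl ketone does not react, and the new carbinol center at cembrane C1 is erased in step 14.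

Step 12
Reactants: 16 Morita–Baylis–Hillman alcohol (as above)
Product: 17 tert-butyl (6R,10R)-10-[(2S,5R)-5-acetyl-5-methyloxolan-2-yl]-3-[(tert-butoxycarbonyl)oxy]-10-hydroxy-6-methyl-2-methylidene-6-[(triethylsilyl)oxy]undec-7-ynoate
Conditions: Boc2O, 4-(dimethylamino)pyridine (cat.), CH2Cl2, 0 °C
Reagents that add atoms: di-tert-butyl dicarbonate, CC(C)(C)OC(=O)OC(=O)OC(C)(C)C
Why: Acylation of the secondary allylic alcohol with Boc2O under nucleophilic catalysis gives the allylic carbonate, the tertiary C8 hydroxyl being too hindered to react.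

Step 13
Reactants: 17 allylic carbonate (as above)
Product: 18 tert-butyl (6R,10R)-3-[(tert-butoxycarbonyl)oxy]-6-methyl-2-methylidene-10-[(2S,5R)-5-methyl-5-{1-[(trimethylsilyl)oxy]ethenyl}oxolan-2-yl]-6-[(triethylsilyl)oxy]-10-[(trimethylsilyl)oxy]undec-7-ynoate
Conditions: LiN(SiMe3)2 (2.3 equiv), Me3SiCl (present from the start), THF, −78 °C
Reagents that add atoms: chlorotrimethylsilane, C[Si](C)(C)Cl
Why: Kinetic deprotonation with in situ silyl trapping gives the silyl enol ether regiospecifically, because the ketone can enolize only toward its methyl group (C4 is fully substituted), and the C8 alkoxide is silylated at the same time.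

Step 14
Reactants: 18 silyl enol ether / allylic carbonate (as above)
Product: 19 tert-butyl 2-[(1R,4R,7S,8R,12R)-4,8,12-trimethyl-3-oxo-4,7-epoxy-12-[(triethylsilyl)oxy]-8-[(trimethylsilyl)oxy]cyclotetradec-10-yn-1-yl]prop-2-enoate
Conditions: hydroquinidine 1,4-phthalazinediyl diether (20 mol%), toluene, 4 Å MS, 40 °C, slow addition to 0.003 M
Reagents that add atoms: none
Why: Proposed new method: the tertiary amine adds SN2′ to C16 of the Morita–Baylis–Hillman carbonate and expels tert-butyl carbonate, which loses CO2; the tert-butoxide so formed desilylates the C2=C3 silyl enol ether, and the enolate, ion-paired with the chiral allylic ammonium, attacks C1 in a second SN2′ step that releases the catalyst and the C15=C16 methylene. The closest known reactions are cinchona-alkaloid-catalysed allylic alkylations of Morita–Baylis–Hillman carbonates with 1,3-dicarbonyl compounds and silyloxyfurans (intermolecular) and amine-mediated SN2′–SN2′ closures of five- and six-membered rings; the extension is to a ketone-derived silyl enol ether and to a 14-membered ring. The 14-membered carbocycle is closed in a 14-exo-trig mode (C2 onto C1 of the C1=C15 ammonium enoate) under high dilution. The new stereocenter C1 (R) is to be set by the catalyst, whose quinuclidinium unit is bound at C16 next to C1 and shields one face of the acyclic acceptor, the nearest substrate stereocenter (C12) being three bonds away; the pseudoenantiomeric hydroquinine catalyst is available should the sense be opposite. The step needs C- over O-allylation, attack at C1 rather than C16, and a single enolate: the ammonium group blocks C16, the ketone can enolize only toward C2, and O8 and O12 are silylated so that no alkoxide competes.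

Step 15
Reactants: 19 macrocyclic tert-butyl ester (as above)
Product: 20 2-[(1R,4R,7S,8R,12R)-8,12-dihydroxy-4,8,12-trimethyl-3-oxo-4,7-epoxycyclotetradec-10-yn-1-yl]prop-2-enoic acid
Conditions: CF3CO2H–CH2Cl2 (1:4), 0 °C; aqueous work-up
Reagents that add atoms: none
Why: Acidolysis removes the tert-butyl ester as isobutene and cleaves both silyl ethers in one operation; the low temperature guards against ionization of the tertiary propargylic carbinol.

Step 16
Reactants: 20 seco acid (as above)
Product: 21 (1R,4R,7S,8R,12R)-lactone of 20 between C17 and O12 (seven-membered α-methylene lactone; C3 ketone, 4,7-epoxy bridge, C8–OH, C10≡C11)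
Conditions: 2-methyl-6-nitrobenzoic anhydride, 4-(dimethylamino)pyridine, Et3N, toluene (0.002 M), rt to 50 °C
Reagents that add atoms: none
Why: Shiina lactonization: the mixed anhydride acylates the tertiary but sterically unencumbered propargylic C12 hydroxyl across the ring (C1 and C12 are 1,4-related, seven-membered ring), whereas the C8 hydroxyl could only close a strained 11-membered alkyne-containing lactone; no stereocenter is touched.

Step 17
Reactants: 21 lactone ketone (as above)
Product: 22 (1R,3S,4R,7S,8R,12R)-3-hydroxy analogue of 21 (C3 carbinol, C10≡C11 alkyne)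
Conditions: (R)-Me-CBS [(3aR)-1-methyl-3,3-diphenyltetrahydro-1H,3H-pyrrolo[1,2-c][1,3,2]oxazaborole] (0.5 equiv), catecholborane, toluene, −78 °C
Reagents that add atoms: none
Why: Corey–Bakshi–Shibata reduction: the (R)-oxazaborolidine delivers hydride to the ketone face defined by the large, fully substituted C4 and the small C2 methylene, giving the (3S)-alcohol under reagent control, while lactone, alkyne and methylene are inert to catecholborane at −78 °C.

Step 18
Reactants: 22 alkynyl diol lactone (as above)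
Product: 24 target, (1R,3S,4R,7S,8R,12R)-3,8-dihydroxy-11-oxo-4,7-epoxycembr-15(16)-en-17,12-olide, via dihydrofuran 23 (not isolated)
Conditions: Ph3PAuNTf2 (5 mol%), 1,4-dioxane–H2O, rt; then pyridinium p-toluenesulfonate, THF–H2O
Reagents that add atoms: water, O
Why: Gold-catalysed 5-endo-dig hydroalkoxylation by the C8 hydroxyl places oxygen on C11 (1,4 to C8) and gives enol ether 23, whose hydrolysis unveils the C11 ketone and the free C8 hydroxyl without touching any stereocenter.

## Compound list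

1 | (R)-(−)-linalool, (3R)-3,7-dimethylocta-1,6-dien-3-ol | C=C[C@](C)(O)CCC=C(C)C | starting material
2 | (2E,6R)-2,6-dimethylocta-2,7-diene-1,6-diol | C=C[C@](C)(O)CC/C=C(\C)CO | intermediate
3 | (3R)-5-[(2R,3R)-3-(hydroxymethyl)-3-methyloxiran-2-yl]-3-methylpent-1-en-3-ol | C=C[C@](C)(O)CC[C@H]1O[C@]1(C)CO | intermediate
4 | (2R)-2-[(2S,5R)-5-ethenyl-5-methyloxolan-2-yl]propane-1,2-diol | C=C[C@@]1(C)CC[C@H](O1)[C@](C)(O)CO | intermediate
5 | (2R)-2-[(2S,5R)-5-ethenyl-5-methyloxolan-2-yl]-2-hydroxypropyl 4-methylbenzenesulfonate | C=C[C@@]1(C)CC[C@H](O1)[C@](C)(O)COS(=O)(=O)c1ccc(C)cc1 | intermediate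
6 | (2R)-2-[(2S,5R)-5-ethenyl-5-methyloxolan-2-yl]-2-methyloxirane | C=C[C@@]1(C)CC[C@H](O1)[C@@]2(C)CO2 | intermediate
7 | geraniol, (2E)-3,7-dimethylocta-2,6-dien-1-ol | CC(C)=CCC/C(C)=C/CO | starting material
8 | [(2R,3R)-3-methyl-3-(4-methylpent-3-en-1-yl)oxiran-2-yl]methanol | CC(C)=CCC[C@@]1(C)O[C@@H]1CO | intermediate
9 | (2S,3R)-2-(chloromethyl)-3-methyl-3-(4-methylpent-3-en-1-yl)oxirane | CC(C)=CCC[C@@]1(C)O[C@@H]1CCl | intermediate
10 | (3R)-3,7-dimethyloct-6-en-1-yn-3-ol | CC(C)=CCC[C@@](C)(O)C#C | intermediate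
11 | {[(3R)-3,7-dimethyloct-6-en-1-yn-3-yl]oxy}triethylsilane | CC(C)=CCC[C@@](C)(O[Si](CC)(CC)CC)C#C | intermediate
12 | (2R,6R)-2-[(2S,5R)-5-ethenyl-5-methyloxolan-2-yl]-6,10-dimethyl-6-[(triethylsilyl)oxy]undec-9-en-4-yn-2-ol | C=C[C@@]1(C)CC[C@H](O1)[C@](C)(O)CC#C[C@](C)(O[Si](CC)(CC)CC)CCC=C(C)C | intermediate
13 | 1-[(2R,5S)-5-{(2R,6R)-2-hydroxy-6,10-dimethyl-6-[(triethylsilyl)oxy]undec-9-en-4-yn-2-yl}-2-methyloxolan-2-yl]ethan-1-one | CC(=O)[C@@]1(C)CC[C@H](O1)[C@](C)(O)CC#C[C@](C)(O[Si](CC)(CC)CC)CCC=C(C)C | intermediate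
14 | (4R,8R)-8-[(2S,5R)-5-acetyl-5-methyloxolan-2-yl]-8-hydroxy-4-methyl-4-[(triethylsilyl)oxy]non-5-ynal | CC(=O)[C@@]1(C)CC[C@H](O1)[C@](C)(O)CC#C[C@](C)(O[Si](CC)(CC)CC)CCC=O | intermediate
15 | tert-butyl prop-2-enoate (tert-butyl acrylate) | C=CC(=O)OC(C)(C)C | starting material
16 | tert-butyl (6R,10R)-10-[(2S,5R)-5-acetyl-5-methyloxolan-2-yl]-3,10-dihydroxy-6-methyl-2-methylidene-6-[(triethylsilyl)oxy]undec-7-ynoate (both C3 epimers) | CC(=O)[C@@]1(C)CC[C@H](O1)[C@](C)(O)CC#C[C@](C)(O[Si](CC)(CC)CC)CCC(O)C(=C)C(=O)OC(C)(C)C | intermediate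
17 | tert-butyl (6R,10R)-10-[(2S,5R)-5-acetyl-5-methyloxolan-2-yl]-3-[(tert-butoxycarbonyl)oxy]-10-hydroxy-6-methyl-2-methylidene-6-[(triethylsilyl)oxy]undec-7-ynoate (both C3 epimers) | CC(=O)[C@@]1(C)CC[C@H](O1)[C@](C)(O)CC#C[C@](C)(O[Si](CC)(CC)CC)CCC(OC(=O)OC(C)(C)C)C(=C)C(=O)OC(C)(C)C | intermediate
18 | tert-butyl (6R,10R)-3-[(tert-butoxycarbonyl)oxy]-6-methyl-2-methylidene-10-[(2S,5R)-5-methyl-5-{1-[(trimethylsilyl)oxy]ethenyl}oxolan-2-yl]-6-[(triethylsilyl)oxy]-10-[(trimethylsilyl)oxy]undec-7-ynoate (both C3 epimers) | C=C(O[Si](C)(C)C)[C@@]1(C)CC[C@H](O1)[C@](C)(O[Si](C)(C)C)CC#C[C@](C)(O[Si](CC)(CC)CC)CCC(OC(=O)OC(C)(C)C)C(=C)C(=O)OC(C)(C)C | intermediate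
19 | tert-butyl 2-[(1R,4R,7S,8R,12R)-4,8,12-trimethyl-3-oxo-4,7-epoxy-12-[(triethylsilyl)oxy]-8-[(trimethylsilyl)oxy]cyclotetradec-10-yn-1-yl]prop-2-enoate | C=C(C(=O)OC(C)(C)C)[C@H]1CC(=O)[C@@]2(C)CC[C@H](O2)[C@](C)(O[Si](C)(C)C)CC#C[C@](C)(O[Si](CC)(CC)CC)CC1 | intermediate
20 | 2-[(1R,4R,7S,8R,12R)-8,12-dihydroxy-4,8,12-trimethyl-3-oxo-4,7-epoxycyclotetradec-10-yn-1-yl]prop-2-enoic acid | C=C(C(=O)O)[C@H]1CC(=O)[C@@]2(C)CC[C@H](O2)[C@](C)(O)CC#C[C@](C)(O)CC1 | intermediate
21 | (1R,4R,7S,8R,12R)-17,12-lactone of 20 (seven-membered α-methylene lactone, C3 ketone, C8–OH, C10≡C11) | C=C1C(=O)O[C@]2(C)CC[C@@H]1CC(=O)[C@@]1(C)CC[C@H](O1)[C@](C)(O)CC#C2 | intermediate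
22 | (1R,3S,4R,7S,8R,12R)-3-hydroxy analogue of 21 | C=C1C(=O)O[C@]2(C)CC[C@@H]1C[C@H](O)[C@@]1(C)CC[C@H](O1)[C@](C)(O)CC#C2 | intermediate
23 | 8,11-epoxy-10-ene (2,3-dihydrofuran) isomer of 22, formed by addition of O8–H across C10≡C11 | C=C1C(=O)O[C@]2(C)CC[C@@H]1C[C@H](O)[C@@]1(C)CC[C@H](O1)[C@@]3(C)CC=C2O3 | intermediate
24 | (1R,3S,4R,7S,8R,12R)-3,8-dihydroxy-11-oxo-4,7-epoxycembr-15(16)-en-17,12-olide | C=C1C(=O)O[C@]2(C)CC[C@@H]1C[C@H](O)[C@@]1(C)CC[C@H](O1)[C@](C)(O)CCC2=O | target

## Step count and risks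

Total step count: 18. Longest linear sequence: 15 steps (from geraniol 7: steps 4–8, then 9–18).

Steps most likely to fail:

1. Step 14 (proposed new method). The cyclization may lose out to oligomerization, the basic ketone enolate may destroy the allylic ammonium by proton transfer (diene formation), or the catalyst may discriminate the two faces of C1 poorly. Fallback, from 14 back to 20, closing the same C1–C2 bond as an alkene by known chemistry: keto aldehyde 14 should undergo an intramolecular aldol condensation (Ba(OH)2·8H2O, wet THF, high dilution) to the 14-membered (E)-enone F1. A copper-catalysed asymmetric conjugate addition of isopropenylmagnesium bromide (CuBr·SMe2, chiral phosphoramidite ligand, Me3SiCl) then sets C1 and gives isopropenyl ketone F2. Catalytic SeO2 with t-BuOOH oxidises the isopropenyl methyl group to the 2-substituted acrolein F3, a Pinnick oxidation gives acrylic acid F4, and HF·pyridine removes the triethylsilyl group to return to seco acid 20.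

2. Step 16. Acylation of the tertiary C12 hydroxyl may be too slow, so that the activated acrylic acid is consumed by oligomerization or by conjugate addition of the acyl-transfer catalyst. Fallback, from 20 back to 21, closing the ring from the other partner: acid 20 is converted (EDC·HCl, C6F5OH, CH2Cl2) into pentafluorophenyl ester F5, and the C12 hydroxyl is then deprotonated (NaN(SiMe3)2, THF, −78 °C to 0 °C, high dilution) so that the tertiary alkoxide attacks the isolated active ester to give 21.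

3. Step 9. The ring oxygen on C4 may steer hydroxypalladation to the terminal carbon (aldehyde instead of methyl ketone), and divalent palladium may also engage the internal alkyne. Fallback, from 6 back to 13, building the acetyl group before the fragments are joined: ozonolysis of the vinyl group of epoxide 6 (O3; Me2S) gives aldehyde F6. MeMgBr (THF, −78 °C) adds to give carbinol F7 as a mixture of C3 epimers. The lithium acetylide of 11 (one extra equivalent of n-BuLi for the free hydroxyl, BF3·OEt2) opens the epoxide to give diol F8, and Dess–Martin periodinane oxidises only the secondary hydroxyl, giving 13.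

Further compounds

F1 | step 14 | (1E,4R,7S,8R,12R)-8-hydroxy-4,8,12-trimethyl-12-[(triethylsilyl)oxy]-4,7-epoxycyclotetradec-1-en-10-yn-3-one (macrocyclic C1=C2 enone) | O=C1/C=C/CC[C@@](C)(O[Si](CC)(CC)CC)C#CC[C@@](C)(O)[C@@H]2CC[C@@]1(C)O2
F2 | step 14 | (1R,4R,7S,8R,12R)-8-hydroxy-4,8,12-trimethyl-1-(prop-1-en-2-yl)-12-[(triethylsilyl)oxy]-4,7-epoxycyclotetradec-10-yn-3-one | CC(=C)[C@H]1CC(=O)[C@@]2(C)CC[C@H](O2)[C@](C)(O)CC#C[C@](C)(O[Si](CC)(CC)CC)CC1
F3 | step 14 | 2-[(1R,4R,7S,8R,12R)-8-hydroxy-4,8,12-trimethyl-3-oxo-12-[(triethylsilyl)oxy]-4,7-epoxycyclotetradec-10-yn-1-yl]prop-2-enal | C=C(C=O)[C@H]1CC(=O)[C@@]2(C)CC[C@H](O2)[C@](C)(O)CC#C[C@](C)(O[Si](CC)(CC)CC)CC1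
F4 | step 14 | 2-[(1R,4R,7S,8R,12R)-8-hydroxy-4,8,12-trimethyl-3-oxo-12-[(triethylsilyl)oxy]-4,7-epoxycyclotetradec-10-yn-1-yl]prop-2-enoic acid | C=C(C(=O)O)[C@H]1CC(=O)[C@@]2(C)CC[C@H](O2)[C@](C)(O)CC#C[C@](C)(O[Si](CC)(CC)CC)CC1
F5 | step 16 | pentafluorophenyl 2-[(1R,4R,7S,8R,12R)-8,12-dihydroxy-4,8,12-trimethyl-3-oxo-4,7-epoxycyclotetradec-10-yn-1-yl]prop-2-enoate | C=C(C(=O)Oc1c(F)c(F)c(F)c(F)c1F)[C@H]2CC(=O)[C@@]3(C)CC[C@H](O3)[C@](C)(O)CC#C[C@](C)(O)CC2
F6 | step 9 | (2R,5S)-2-methyl-5-[(2R)-2-methyloxiran-2-yl]oxolane-2-carbaldehyde | O=C[C@@]1(C)CC[C@H](O1)[C@@]2(C)CO2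
F7 | step 9 | 1-{(2R,5S)-2-methyl-5-[(2R)-2-methyloxiran-2-yl]oxolan-2-yl}ethan-1-ol (both carbinol epimers) | CC(O)[C@@]1(C)CC[C@H](O1)[C@@]2(C)CO2
F8 | step 9 | (2R,6R)-2-[(2S,5R)-5-(1-hydroxyethyl)-5-methyloxolan-2-yl]-6,10-dimethyl-6-[(triethylsilyl)oxy]undec-9-en-4-yn-2-ol (both carbinol epimers) | CC(O)[C@@]1(C)CC[C@H](O1)[C@](C)(O)CC#C[C@](C)(O[Si](CC)(CC)CC)CCC=C(C)C
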